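## Retrosynthetic overview

1. Target ⇐ 8-O-angeloylation and desilylation of an 8-hydroxy macrolactone; the ester goes on last.
2. Ten-membered carbocycle and cis-fused α-methylene lactone ⇐ C6–C7 closure of a furanone-templated allylsilane aldehyde, then lactonisation.
3. C8–O stereocentre ⇐ invertive C–O bond formation (Mitsunobu aryl ether) on the 8-epi alcohol; furanone ⇐ C–O cycloisomerisation (O–C3 bond) of a 1-C-alkynyl ketofuranose, which also frees that C8 hydroxyl.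
4. Alkynyl ketofuranose ⇐ lithium acetylide (C2–C6, Marshall propargylation) + a lactone (C1, C7–C13) made from 2-C-methyl-D-ribono-1,4-lactone, which supplies C9 and C10.
5. Ring order: furanone first, then the carbocycle (a nine-membered oxacycle) through C6–C7, then the lactone.

Assumption: carbons are labelled C1–C15 in germacrane order as in the target (C1 ketone, C2=C3, C4 methyl-bearing, C6 lactone carbinol, C8 ester carbinol, C10 quaternary, C11–C13 lactone) for all intermediates; commercial aqueous 2,2-dimethoxyacetaldehyde is dried before use.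

## Route

Step 1
Reactants: 1 (R)-but-3-yn-2-ol
Product: 2 (R)-but-3-yn-2-yl methanesulfonate
Conditions: MsCl, Et3N, CH2Cl2, −78 to 0 °C
Reagents that add atoms: methanesulfonyl chloride, CS(=O)(=O)Cl
Why: O-sulfonylation of the secondary propargylic alcohol gives the leaving group for the Marshall reaction and does not touch the stereocentre.

Step 2
Reactants: 2 (R)-but-3-yn-2-yl methanesulfonate, 3 2,2-dimethoxyacetaldehyde
Product: 5 (2S,3S)-1,1-dimethoxy-3-methylpent-4-yn-2-ol, via allenylindium 4 (not isolated)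
Conditions: Pd(OAc)2 (5 mol %), PPh3 (5 mol %), InI (indium monoiodide, 1.4 equiv), THF/HMPA 3:1, 0 °C to rt
Reagents that add atoms: none
Why: Marshall propargylation: zerovalent palladium ionises the mesylate anti (SN2') to an allenylpalladium, indium monoiodide converts it into allenylindium 4, and 4 adds to the aldehyde through a cyclic SE2' transition state, so the (R)-mesylate sets the methyl-bearing carbon (3S, the later C4) and the anti-selective addition sets the carbinol carbon (2S, the later C5).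

Step 3
Reactants: 5 (2S,3S)-1,1-dimethoxy-3-methylpent-4-yn-2-ol
Product: 6 tert-butyl{[(2S,3S)-1,1-dimethoxy-3-methylpent-4-yn-2-yl]oxy}dimethylsilane
Conditions: TBSCl, imidazole, DMAP (cat.), DMF, 40 °C
Reagents that add atoms: tert-butyldimethylsilyl chloride, CC(C)(C)[Si](C)(C)Cl
Why: Silyl ether formation on the only hydroxyl under chloride/imidazole conditions leaves the dimethyl acetal intact and gives a non-chelating C5 oxygen for later Felkin control.

Step 4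
Reactants: 7 ethyl (triphenyl-λ5-phosphanylidene)acetate, 8 (iodomethyl)trimethylsilane
Product: 10 ethyl 2-(triphenyl-λ5-phosphanylidene)-3-(trimethylsilyl)propanoate, via phosphonium iodide 9 (not isolated)
Conditions: MeCN, 80 °C; then 1 M NaOH, CH2Cl2, 0 °C
Reagents that add atoms: none
Why: C-alkylation of a stabilised phosphorus ylide by the α-silyl iodide and deprotonation of the phosphonium salt (Bestmann-type ylide alkylation) give the reagent that later delivers C11–C13 with the allylsilane already in place.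

Step 5
Reactants: 11 2-C-methyl-D-ribono-1,4-lactone
Product: 12 (3R,4R,5R)-4-(tert-butyldimethylsilyloxy)-5-[(tert-butyldimethylsilyloxy)methyl]-3-hydroxy-3-methyloxolan-2-one
Conditions: TBSCl (2.5 equiv), imidazole, DMAP (cat.), DMF, 40 °C
Reagents that add atoms: tert-butyldimethylsilyl chloride, CC(C)(C)[Si](C)(C)Cl
Why: Silyl ether formation is fast at the primary and the secondary hydroxyl while the tertiary, carbonyl-flanked C10 hydroxyl stays free; C8 (R), C9 (R) and C10 (R) come unchanged from the sugar.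

Step 6
Reactants: 12 (3R,4R,5R)-4-(tert-butyldimethylsilyloxy)-5-[(tert-butyldimethylsilyloxy)methyl]-3-hydroxy-3-methyloxolan-2-one
Product: 13 (3R,4R,5R)-4-(tert-butyldimethylsilyloxy)-3-hydroxy-5-(hydroxymethyl)-3-methyloxolan-2-one
Conditions: HF·pyridine, pyridine, THF, 0 °C
Reagents that add atoms: none
Why: Fluoride-mediated desilylation is much faster at the primary than at the hindered secondary silyl ether, so only the C7 hydroxyl is freed.

Step 7
Reactants: 13 (3R,4R,5R)-4-(tert-butyldimethylsilyloxy)-3-hydroxy-5-(hydroxymethyl)-3-methyloxolan-2-one, 10 ethyl 2-(triphenyl-λ5-phosphanylidene)-3-(trimethylsilyl)propanoate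
Product: 15 ethyl (2Z)-3-[(2R,3R,4R)-3-(tert-butyldimethylsilyloxy)-4-hydroxy-4-methyl-5-oxooxolan-2-yl]-2-[(trimethylsilyl)methyl]prop-2-enoate, via aldehyde 14 (not isolated)
Conditions: Dess–Martin periodinane, NaHCO3, CH2Cl2, rt; then 10 (1.3 equiv), rt to 40 °C
Reagents that add atoms: none
Why: Dess–Martin oxidation and Wittig olefination in one flask avoid isolating the hydrate-prone aldehyde 14; the stabilised ylide gives the isomer with C8 cis to CH2SiMe3 (trans to the ester), and C8 stays in the ribo configuration, which is the more stable epimer.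

Step 8
Reactants: 6 tert-butyl{[(2S,3S)-1,1-dimethoxy-3-methylpent-4-yn-2-yl]oxy}dimethylsilane, 15 ethyl (2Z)-3-[(2R,3R,4R)-3-(tert-butyldimethylsilyloxy)-4-hydroxy-4-methyl-5-oxooxolan-2-yl]-2-[(trimethylsilyl)methyl]prop-2-enoate
Product: 17 ethyl (2Z)-3-[(2R,3R,4R)-3-(tert-butyldimethylsilyloxy)-5-{(3S,4S)-4-(tert-butyldimethylsilyloxy)-5,5-dimethoxy-3-methylpent-1-yn-1-yl}-4,5-dihydroxy-4-methyloxolan-2-yl]-2-[(trimethylsilyl)methyl]prop-2-enoate (both C5 anomers), via lithium acetylide 16 (not isolated)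
Conditions: 6, n-BuLi, THF, −78 °C; 15 + LiN(SiMe3)2 (1.0 equiv), THF, −78 °C; combine, −78 °C, 1 h; AcOH
Reagents that add atoms: none
Why: 1,2-Addition of a lithium acetylide to the γ-lactone stops at the lithium lactolate, the lactone being far more electrophilic than the hindered trisubstituted enoate, and prior deprotonation of the tertiary hydroxyl keeps it from quenching the acetylide; no existing stereocentre is touched.

Step 9
Reactants: 17 ethyl (2Z)-3-[(2R,3R,4R)-3-(tert-butyldimethylsilyloxy)-5-{(3S,4S)-4-(tert-butyldimethylsilyloxy)-5,5-dimethoxy-3-methylpent-1-yn-1-yl}-4,5-dihydroxy-4-methyloxolan-2-yl]-2-[(trimethylsilyl)methyl]prop-2-enoate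
Product: 18 ethyl (2Z,4R,5R)-5-(tert-butyldimethylsilyloxy)-5-{(2R)-5-[(2R,3S)-3-(tert-butyldimethylsilyloxy)-4,4-dimethoxybutan-2-yl]-2-methyl-3-oxo-2,3-dihydrofuran-2-yl}-4-hydroxy-2-[(trimethylsilyl)methyl]pent-2-enoate
Conditions: Ph3PAuNTf2 (5 mol %), 4 Å MS, CH2Cl2, rt
Reagents that add atoms: none
Why: Proposed new method: gold-catalysed ring-chain relay cycloisomerisation of a 1-C-alkynyl ketofuranose, in which hemiketal 17 acts as a masked γ,α'-dihydroxy ynone: π-activation of the alkyne by cationic monovalent gold lets the free tertiary C10 hydroxyl add 5-endo-dig at C3 (on the hemiketal itself, whose C1–O8 bond then collapses to the ketone, or on the small equilibrium share of open ynone), protodeauration gives the 3(2H)-furanone and releases the C8 hydroxyl, the C9 oxygen being silylated so that no six-membered pyranone can form; the closest known reaction type is the gold-catalysed 5-endo-dig cyclisation of open-chain α'-hydroxy ynones to 3(2H)-furanones, and no stereocentre is created (C10 is retained).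

Step 10
Reactants: 18 ethyl (2Z,4R,5R)-5-(tert-butyldimethylsilyloxy)-5-{(2R)-5-[(2R,3S)-3-(tert-butyldimethylsilyloxy)-4,4-dimethoxybutan-2-yl]-2-methyl-3-oxo-2,3-dihydrofuran-2-yl}-4-hydroxy-2-[(trimethylsilyl)methyl]pent-2-enoate
Product: 19 ethyl (2Z,4S,5R)-5-(tert-butyldimethylsilyloxy)-5-{(2R)-5-[(2R,3S)-3-(tert-butyldimethylsilyloxy)-4,4-dimethoxybutan-2-yl]-2-methyl-3-oxo-2,3-dihydrofuran-2-yl}-4-(4-methoxyphenoxy)-2-[(trimethylsilyl)methyl]pent-2-enoate
Conditions: 4-methoxyphenol, PPh3, DIAD, toluene, 0 °C to rt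
Reagents that add atoms: 4-methoxyphenol, COc1ccc(O)cc1
Why: Mitsunobu etherification: SN2 displacement of the oxyphosphonium by phenoxide inverts the allylic C8 centre (R to S), so this C–O bond formation sets the C8 configuration of the target and leaves an aryl ether that is a poor leaving group next to the allylsilane and can later be removed oxidatively.

Step 11
Reactants: 19 ethyl (2Z,4S,5R)-5-(tert-butyldimethylsilyloxy)-5-{(2R)-5-[(2R,3S)-3-(tert-butyldimethylsilyloxy)-4,4-dimethoxybutan-2-yl]-2-methyl-3-oxo-2,3-dihydrofuran-2-yl}-4-(4-methoxyphenoxy)-2-[(trimethylsilyl)methyl]pent-2-enoate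
Product: 20 ethyl (2Z,4S,5R)-5-(tert-butyldimethylsilyloxy)-5-{(2R)-5-[(2R,3S)-3-(tert-butyldimethylsilyloxy)-4-oxobutan-2-yl]-2-methyl-3-oxo-2,3-dihydrofuran-2-yl}-4-(4-methoxyphenoxy)-2-[(trimethylsilyl)methyl]pent-2-enoate
Conditions: TFA/H2O 9:1, CH2Cl2, 0 °C
Reagents that add atoms: water, O
Why: Acid-catalysed acetal hydrolysis frees the C6 aldehyde; the ester-deactivated allylsilane resists protodesilylation, and the secondary silyl ethers and the aryl ether survive brief aqueous acid at 0 °C.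

Step 12
Reactants: 20 ethyl (2Z,4S,5R)-5-(tert-butyldimethylsilyloxy)-5-{(2R)-5-[(2R,3S)-3-(tert-butyldimethylsilyloxy)-4-oxobutan-2-yl]-2-methyl-3-oxo-2,3-dihydrofuran-2-yl}-4-(4-methoxyphenoxy)-2-[(trimethylsilyl)methyl]pent-2-enoate
Product: 22 (4R,5S,6R,7R,8S,9R,10R)-5,9-bis(tert-butyldimethylsilyloxy)-8-(4-methoxyphenoxy)-1-oxo-3,10-epoxygermacra-2,11(13)-dien-12,6-olide, via hydroxy ester 21 (not isolated)
Conditions: BF3·OEt2 (3 equiv), CH2Cl2 (2 mM), −78 to −20 °C; aq. NaHCO3; then p-TsOH·H2O (10 mol %), CH2Cl2, rt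
Reagents that add atoms: none
Why: Intramolecular Hosomi–Sakurai allylation then acid-catalysed lactonisation: the BF3-activated aldehyde is attacked at C7 by the allylsilane (SE2', silicon lost as Me3SiF), closing the ten-membered carbocycle on the furanone template; Felkin–Anh addition anti to the C5 silyloxy group is expected to set 6R, and with H8 held in the alkene plane by A(1,3) strain the aldehyde enters anti to the C8–C9 bond to set C7 (C11 cis to both flanking oxygens), so the syn C6/C7 hydroxy ester 21 lactonises to the cis-fused α-methylene lactone, only the C6 hydroxyl being free to do so.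

Step 13
Reactants: 22 (4R,5S,6R,7R,8S,9R,10R)-5,9-bis(tert-butyldimethylsilyloxy)-8-(4-methoxyphenoxy)-1-oxo-3,10-epoxygermacra-2,11(13)-dien-12,6-olide
Product: 23 (4R,5S,6R,7R,8S,9R,10R)-5,9-bis(tert-butyldimethylsilyloxy)-8-hydroxy-1-oxo-3,10-epoxygermacra-2,11(13)-dien-12,6-olide
Conditions: (NH4)2Ce(NO3)6 (2.5 equiv), pyridine, MeCN/H2O 4:1, 0 °C
Reagents that add atoms: none
Why: Oxidative dearylation: tetravalent cerium oxidises the 4-methoxyphenyl ether to benzoquinone and frees only the C8 hydroxyl, the buffered cold conditions sparing the silyl ethers, the furanone and the α-methylene lactone.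

Step 14
Reactants: 23 (4R,5S,6R,7R,8S,9R,10R)-5,9-bis(tert-butyldimethylsilyloxy)-8-hydroxy-1-oxo-3,10-epoxygermacra-2,11(13)-dien-12,6-olide, 24 angelic acid
Product: 26 (4R,5S,6R,7S,8S,9R,10R)-8-angeloyloxy-5,9-bis(tert-butyldimethylsilyloxy)-1-oxo-3,10-epoxygermacra-2,11(13)-dien-12,6-olide, via mixed anhydride 25 (not isolated)
Conditions: 24, 2,4,6-trichlorobenzoyl chloride, Et3N, toluene, rt; then 23, 80 °C
Reagents that add atoms: none
Why: Yamaguchi esterification through mixed anhydride 25 acylates the hindered secondary C8 hydroxyl with retention at carbon and without base-induced Z to E isomerisation of the angelate.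

Step 15
Reactants: 26 (4R,5S,6R,7S,8S,9R,10R)-8-angeloyloxy-5,9-bis(tert-butyldimethylsilyloxy)-1-oxo-3,10-epoxygermacra-2,11(13)-dien-12,6-olide
Product: 27 (4R,5S,6R,7S,8S,9R,10R)-8-angeloyloxy-5,9-dihydroxy-1-oxo-3,10-epoxygermacra-2,11(13)-dien-12,6-olide (CNP0206920.1)
Conditions: HF·pyridine, pyridine, THF, 0 °C to rt
Reagents that add atoms: none
Why: Fluoride-mediated desilylation under buffered, non-basic conditions removes both secondary silyl ethers without opening or migrating the lactone, adding to the α-methylene group or cleaving the angelate.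

## Compound list

1 | (R)-but-3-yn-2-ol | C[C@@H](O)C#C | starting material
2 | (R)-but-3-yn-2-yl methanesulfonate | C[C@@H](OS(C)(=O)=O)C#C | intermediate
3 | 2,2-dimethoxyacetaldehyde | COC(OC)C=O | starting material
4 | (aS)-buta-1,2-dien-1-ylindium iodide methanesulfonate (allenylindium) | C[CH]=[C@@]=[CH][In](I)OS(C)(=O)=O | intermediate
5 | (2S,3S)-1,1-dimethoxy-3-methylpent-4-yn-2-ol | COC(OC)[C@@H](O)[C@@H](C)C#C | intermediate
6 | tert-butyl{[(2S,3S)-1,1-dimethoxy-3-methylpent-4-yn-2-yl]oxy}dimethylsilane | COC(OC)[C@@H](O[Si](C)(C)C(C)(C)C)[C@@H](C)C#C | intermediate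
7 | ethyl (triphenyl-λ5-phosphanylidene)acetate | CCOC(=O)C=P(c1ccccc1)(c1ccccc1)c1ccccc1 | starting material
8 | (iodomethyl)trimethylsilane | C[Si](C)(C)CI | starting material
9 | [1-ethoxy-1-oxo-3-(trimethylsilyl)propan-2-yl]triphenylphosphonium iodide (racemic) | CCOC(=O)C(C[Si](C)(C)C)[P+](c1ccccc1)(c1ccccc1)c1ccccc1.[I-] | intermediate
10 | ethyl 2-(triphenyl-λ5-phosphanylidene)-3-(trimethylsilyl)propanoate | CCOC(=O)C(C[Si](C)(C)C)=P(c1ccccc1)(c1ccccc1)c1ccccc1 | intermediate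
11 | 2-C-methyl-D-ribono-1,4-lactone, (3R,4R,5R)-3,4-dihydroxy-5-(hydroxymethyl)-3-methyloxolan-2-one | O=C1[C@](C)(O)[C@H](O)[C@@H](CO)O1 | starting material
12 | (3R,4R,5R)-4-(tert-butyldimethylsilyloxy)-5-[(tert-butyldimethylsilyloxy)methyl]-3-hydroxy-3-methyloxolan-2-one | O=C1[C@](C)(O)[C@H](O[Si](C)(C)C(C)(C)C)[C@@H](CO[Si](C)(C)C(C)(C)C)O1 | intermediate
13 | (3R,4R,5R)-4-(tert-butyldimethylsilyloxy)-3-hydroxy-5-(hydroxymethyl)-3-methyloxolan-2-one | O=C1[C@](C)(O)[C@H](O[Si](C)(C)C(C)(C)C)[C@@H](CO)O1 | intermediate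
14 | (2S,3R,4R)-3-(tert-butyldimethylsilyloxy)-4-hydroxy-4-methyl-5-oxooxolane-2-carbaldehyde | O=C1[C@](C)(O)[C@H](O[Si](C)(C)C(C)(C)C)[C@@H](C=O)O1 | intermediate
15 | ethyl (2Z)-3-[(2R,3R,4R)-3-(tert-butyldimethylsilyloxy)-4-hydroxy-4-methyl-5-oxooxolan-2-yl]-2-[(trimethylsilyl)methyl]prop-2-enoate | O=C1[C@](C)(O)[C@H](O[Si](C)(C)C(C)(C)C)[C@@H](/C=C(\C[Si](C)(C)C)C(=O)OCC)O1 | intermediate
16 | {(3S,4S)-4-(tert-butyldimethylsilyloxy)-5,5-dimethoxy-3-methylpent-1-yn-1-yl}lithium | [Li]C#C[C@H](C)[C@H](O[Si](C)(C)C(C)(C)C)C(OC)OC | intermediate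
17 | ethyl (2Z)-3-[(2R,3R,4R)-3-(tert-butyldimethylsilyloxy)-5-{(3S,4S)-4-(tert-butyldimethylsilyloxy)-5,5-dimethoxy-3-methylpent-1-yn-1-yl}-4,5-dihydroxy-4-methyloxolan-2-yl]-2-[(trimethylsilyl)methyl]prop-2-enoate (both C5 anomers; hemiketal carbon left undefined) | OC1(C#C[C@H](C)[C@H](O[Si](C)(C)C(C)(C)C)C(OC)OC)[C@](C)(O)[C@H](O[Si](C)(C)C(C)(C)C)[C@@H](/C=C(\C[Si](C)(C)C)C(=O)OCC)O1 | intermediate
18 | ethyl (2Z,4R,5R)-5-(tert-butyldimethylsilyloxy)-5-{(2R)-5-[(2R,3S)-3-(tert-butyldimethylsilyloxy)-4,4-dimethoxybutan-2-yl]-2-methyl-3-oxo-2,3-dihydrofuran-2-yl}-4-hydroxy-2-[(trimethylsilyl)methyl]pent-2-enoate | COC(OC)[C@@H](O[Si](C)(C)C(C)(C)C)[C@@H](C)C1=CC(=O)[C@](C)(O1)[C@H](O[Si](C)(C)C(C)(C)C)[C@H](O)/C=C(\C[Si](C)(C)C)C(=O)OCC | intermediate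
19 | ethyl (2Z,4S,5R)-5-(tert-butyldimethylsilyloxy)-5-{(2R)-5-[(2R,3S)-3-(tert-butyldimethylsilyloxy)-4,4-dimethoxybutan-2-yl]-2-methyl-3-oxo-2,3-dihydrofuran-2-yl}-4-(4-methoxyphenoxy)-2-[(trimethylsilyl)methyl]pent-2-enoate | COC(OC)[C@@H](O[Si](C)(C)C(C)(C)C)[C@@H](C)C1=CC(=O)[C@](C)(O1)[C@H](O[Si](C)(C)C(C)(C)C)[C@@H](Oc2ccc(OC)cc2)/C=C(\C[Si](C)(C)C)C(=O)OCC | intermediate
20 | ethyl (2Z,4S,5R)-5-(tert-butyldimethylsilyloxy)-5-{(2R)-5-[(2R,3S)-3-(tert-butyldimethylsilyloxy)-4-oxobutan-2-yl]-2-methyl-3-oxo-2,3-dihydrofuran-2-yl}-4-(4-methoxyphenoxy)-2-[(trimethylsilyl)methyl]pent-2-enoate | O=C[C@@H](O[Si](C)(C)C(C)(C)C)[C@@H](C)C1=CC(=O)[C@](C)(O1)[C@H](O[Si](C)(C)C(C)(C)C)[C@@H](Oc2ccc(OC)cc2)/C=C(\C[Si](C)(C)C)C(=O)OCC | intermediate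
21 | ethyl (4R,5S,6R,7S,8S,9R,10R)-5,9-bis(tert-butyldimethylsilyloxy)-6-hydroxy-8-(4-methoxyphenoxy)-1-oxo-3,10-epoxygermacra-2,11(13)-dien-12-oate | C=C(C(=O)OCC)[C@@H]1[C@H](Oc2ccc(OC)cc2)[C@@H](O[Si](C)(C)C(C)(C)C)[C@@]2(C)OC(=CC2=O)[C@H](C)[C@H](O[Si](C)(C)C(C)(C)C)[C@@H]1O | intermediate
22 | (4R,5S,6R,7R,8S,9R,10R)-5,9-bis(tert-butyldimethylsilyloxy)-8-(4-methoxyphenoxy)-1-oxo-3,10-epoxygermacra-2,11(13)-dien-12,6-olide | C=C1C(=O)O[C@H]2[C@@H](O[Si](C)(C)C(C)(C)C)[C@@H](C)C3=CC(=O)[C@](C)(O3)[C@H](O[Si](C)(C)C(C)(C)C)[C@@H](Oc4ccc(OC)cc4)[C@@H]12 | intermediate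
23 | (4R,5S,6R,7R,8S,9R,10R)-5,9-bis(tert-butyldimethylsilyloxy)-8-hydroxy-1-oxo-3,10-epoxygermacra-2,11(13)-dien-12,6-olide | C=C1C(=O)O[C@H]2[C@@H](O[Si](C)(C)C(C)(C)C)[C@@H](C)C3=CC(=O)[C@](C)(O3)[C@H](O[Si](C)(C)C(C)(C)C)[C@@H](O)[C@@H]12 | intermediate
24 | angelic acid, (2Z)-2-methylbut-2-enoic acid | C/C=C(/C)C(=O)O | starting material
25 | (2Z)-2-methylbut-2-enoic 2,4,6-trichlorobenzoic anhydride | C/C=C(/C)C(=O)OC(=O)c1c(Cl)cc(Cl)cc1Cl | intermediate
26 | (4R,5S,6R,7S,8S,9R,10R)-8-angeloyloxy-5,9-bis(tert-butyldimethylsilyloxy)-1-oxo-3,10-epoxygermacra-2,11(13)-dien-12,6-olide | C=C1C(=O)O[C@H]2[C@@H](O[Si](C)(C)C(C)(C)C)[C@@H](C)C3=CC(=O)[C@](C)(O3)[C@H](O[Si](C)(C)C(C)(C)C)[C@@H](OC(=O)/C(C)=C\C)[C@@H]12 | intermediate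
27 | (4R,5S,6R,7S,8S,9R,10R)-8-angeloyloxy-5,9-dihydroxy-1-oxo-3,10-epoxygermacra-2,11(13)-dien-12,6-olide (CNP0206920.1) | C=C1C(=O)O[C@H]2[C@@H](O)[C@@H](C)C3=CC(=O)[C@](C)(O3)[C@H](O)[C@@H](OC(=O)/C(C)=C\C)[C@@H]12 | target

## Step count and risks

Total step count: 15. Longest linear sequence: 11 steps (steps 1–3 then 8–15; the sugar branch, steps 5–7 then 8–15, is equally long).

The three steps most likely to fail:

Step 12 (ring closure) is the weakest step. A medium ring is formed by an ester-deactivated allylsilane, both new stereocentres (C6, C7) rest on transition-state models, and 1,4-elimination of the δ-oxygen group could compete. The fallback replaces the silicon donor by an organochromium reagent and sets out from 20. N-Bromosuccinimide (CH2Cl2, −78 °C) gives, by ipso-bromodesilylation with allylic shift, the allylic bromide ethyl (4R,5R)-3-bromo-5-(tert-butyldimethylsilyloxy)-5-{(2R)-5-[(2R,3S)-3-(tert-butyldimethylsilyloxy)-4-oxobutan-2-yl]-2-methyl-3-oxo-2,3-dihydrofuran-2-yl}-4-(4-methoxyphenoxy)-2-methylidenepentanoate F1 (both C3 epimers). CrCl2 (THF, high dilution) then closes the ring by a Nozaki–Hiyama allylation through an ester-chelated six-membered transition state, which favours the syn adduct, to give hydroxy ester 21; acid lactonisation brings the fallback back to the route at 22.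

Step 9 (the new gold relay) may stall if the hemiketal does not open or react under gold catalysis. The fallback uses only known chemistry and sets out from 15. The lactone is opened with MeNH(OMe)·HCl/AlMe3 to the Weinreb amide ethyl (2Z,4R,5R,6R)-5-(tert-butyldimethylsilyloxy)-4,6-dihydroxy-7-[methoxy(methyl)amino]-6-methyl-7-oxo-2-[(trimethylsilyl)methyl]hept-2-enoate F2. Mitsunobu etherification with 4-methoxyphenol inverts C8 and gives ethyl (2Z,4S,5R,6R)-5-(tert-butyldimethylsilyloxy)-6-hydroxy-7-[methoxy(methyl)amino]-4-(4-methoxyphenoxy)-6-methyl-7-oxo-2-[(trimethylsilyl)methyl]hept-2-enoate F3. Lithium acetylide 16 (2.2 equiv) then gives the open-chain α'-hydroxy ynone ethyl (2Z,4S,5R,6R,10S,11S)-5,11-bis(tert-butyldimethylsilyloxy)-6-hydroxy-12,12-dimethoxy-4-(4-methoxyphenoxy)-6,10-dimethyl-7-oxo-2-[(trimethylsilyl)methyl]dodec-2-en-8-ynoate F4, which cannot form a hemiketal. The established gold-catalysed 5-endo-dig closure of free α'-hydroxy ynones converts F4 into 19, where the fallback comes back to the route.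

Step 10 (Mitsunobu etherification) has a hindered allylic alcohol next to a silyloxy-bearing carbon and a weakly acidic phenol. The fallback inverts C8 by oxidation and reduction instead and sets out from 18.
- Dess–Martin oxidation gives the enone ethyl (2Z,5S)-5-(tert-butyldimethylsilyloxy)-5-{(2R)-5-[(2R,3S)-3-(tert-butyldimethylsilyloxy)-4,4-dimethoxybutan-2-yl]-2-methyl-3-oxo-2,3-dihydrofuran-2-yl}-4-oxo-2-[(trimethylsilyl)methyl]pent-2-enoate F5.
- Reduction with (S)-2-methyl-CBS-oxazaborolidine and catecholborane (alkenyl as the large group) gives the 8S alcohol ethyl (2Z,4S,5R)-5-(tert-butyldimethylsilyloxy)-5-{(2R)-5-[(2R,3S)-3-(tert-butyldimethylsilyloxy)-4,4-dimethoxybutan-2-yl]-2-methyl-3-oxo-2,3-dihydrofuran-2-yl}-4-hydroxy-2-[(trimethylsilyl)methyl]pent-2-enoate F6.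
- TFA/H2O gives the hydroxy aldehyde ethyl (2Z,4S,5R)-5-(tert-butyldimethylsilyloxy)-5-{(2R)-5-[(2R,3S)-3-(tert-butyldimethylsilyloxy)-4-oxobutan-2-yl]-2-methyl-3-oxo-2,3-dihydrofuran-2-yl}-4-hydroxy-2-[(trimethylsilyl)methyl]pent-2-enoate F7.
- TESCl/imidazole gives the triethylsilyl ether ethyl (2Z,4S,5R)-5-(tert-butyldimethylsilyloxy)-5-{(2R)-5-[(2R,3S)-3-(tert-butyldimethylsilyloxy)-4-oxobutan-2-yl]-2-methyl-3-oxo-2,3-dihydrofuran-2-yl}-4-(triethylsilyloxy)-2-[(trimethylsilyl)methyl]pent-2-enoate F8.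
- BF3·OEt2 closure as in step 12 goes through the hydroxy ester ethyl (4R,5S,6R,7S,8S,9R,10R)-5,9-bis(tert-butyldimethylsilyloxy)-6-hydroxy-8-(triethylsilyloxy)-1-oxo-3,10-epoxygermacra-2,11(13)-dien-12-oate F9 to the lactone (4R,5S,6R,7S,8S,9R,10R)-5,9-bis(tert-butyldimethylsilyloxy)-8-(triethylsilyloxy)-1-oxo-3,10-epoxygermacra-2,11(13)-dien-12,6-olide F10.
- PPTS in MeOH removes the triethylsilyl group selectively, and the fallback comes back to the route at 23.

## Further compounds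

F1 | step 12 | ethyl (4R,5R)-3-bromo-5-(tert-butyldimethylsilyloxy)-5-{(2R)-5-[(2R,3S)-3-(tert-butyldimethylsilyloxy)-4-oxobutan-2-yl]-2-methyl-3-oxo-2,3-dihydrofuran-2-yl}-4-(4-methoxyphenoxy)-2-methylidenepentanoate (both C3 epimers) | O=C[C@@H](O[Si](C)(C)C(C)(C)C)[C@@H](C)C1=CC(=O)[C@](C)(O1)[C@H](O[Si](C)(C)C(C)(C)C)[C@@H](Oc2ccc(OC)cc2)C(Br)C(=C)C(=O)OCC
F2 | step 9 | ethyl (2Z,4R,5R,6R)-5-(tert-butyldimethylsilyloxy)-4,6-dihydroxy-7-[methoxy(methyl)amino]-6-methyl-7-oxo-2-[(trimethylsilyl)methyl]hept-2-enoate | CON(C)C(=O)[C@](C)(O)[C@H](O[Si](C)(C)C(C)(C)C)[C@H](O)/C=C(\C[Si](C)(C)C)C(=O)OCC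
F3 | step 9 | ethyl (2Z,4S,5R,6R)-5-(tert-butyldimethylsilyloxy)-6-hydroxy-7-[methoxy(methyl)amino]-4-(4-methoxyphenoxy)-6-methyl-7-oxo-2-[(trimethylsilyl)methyl]hept-2-enoate | CON(C)C(=O)[C@](C)(O)[C@H](O[Si](C)(C)C(C)(C)C)[C@@H](Oc1ccc(OC)cc1)/C=C(\C[Si](C)(C)C)C(=O)OCC
F4 | step 9 | ethyl (2Z,4S,5R,6R,10S,11S)-5,11-bis(tert-butyldimethylsilyloxy)-6-hydroxy-12,12-dimethoxy-4-(4-methoxyphenoxy)-6,10-dimethyl-7-oxo-2-[(trimethylsilyl)methyl]dodec-2-en-8-ynoate | COC(OC)[C@@H](O[Si](C)(C)C(C)(C)C)[C@@H](C)C#CC(=O)[C@](C)(O)[C@H](O[Si](C)(C)C(C)(C)C)[C@@H](Oc1ccc(OC)cc1)/C=C(\C[Si](C)(C)C)C(=O)OCC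
F5 | step 10 | ethyl (2Z,5S)-5-(tert-butyldimethylsilyloxy)-5-{(2R)-5-[(2R,3S)-3-(tert-butyldimethylsilyloxy)-4,4-dimethoxybutan-2-yl]-2-methyl-3-oxo-2,3-dihydrofuran-2-yl}-4-oxo-2-[(trimethylsilyl)methyl]pent-2-enoate | COC(OC)[C@@H](O[Si](C)(C)C(C)(C)C)[C@@H](C)C1=CC(=O)[C@](C)(O1)[C@H](O[Si](C)(C)C(C)(C)C)C(=O)/C=C(\C[Si](C)(C)C)C(=O)OCC
F6 | step 10 | ethyl (2Z,4S,5R)-5-(tert-butyldimethylsilyloxy)-5-{(2R)-5-[(2R,3S)-3-(tert-butyldimethylsilyloxy)-4,4-dimethoxybutan-2-yl]-2-methyl-3-oxo-2,3-dihydrofuran-2-yl}-4-hydroxy-2-[(trimethylsilyl)methyl]pent-2-enoate | COC(OC)[C@@H](O[Si](C)(C)C(C)(C)C)[C@@H](C)C1=CC(=O)[C@](C)(O1)[C@H](O[Si](C)(C)C(C)(C)C)[C@@H](O)/C=C(\C[Si](C)(C)C)C(=O)OCC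
F7 | step 10 | ethyl (2Z,4S,5R)-5-(tert-butyldimethylsilyloxy)-5-{(2R)-5-[(2R,3S)-3-(tert-butyldimethylsilyloxy)-4-oxobutan-2-yl]-2-methyl-3-oxo-2,3-dihydrofuran-2-yl}-4-hydroxy-2-[(trimethylsilyl)methyl]pent-2-enoate | O=C[C@@H](O[Si](C)(C)C(C)(C)C)[C@@H](C)C1=CC(=O)[C@](C)(O1)[C@H](O[Si](C)(C)C(C)(C)C)[C@@H](O)/C=C(\C[Si](C)(C)C)C(=O)OCC
F8 | step 10 | ethyl (2Z,4S,5R)-5-(tert-butyldimethylsilyloxy)-5-{(2R)-5-[(2R,3S)-3-(tert-butyldimethylsilyloxy)-4-oxobutan-2-yl]-2-methyl-3-oxo-2,3-dihydrofuran-2-yl}-4-(triethylsilyloxy)-2-[(trimethylsilyl)methyl]pent-2-enoate | O=C[C@@H](O[Si](C)(C)C(C)(C)C)[C@@H](C)C1=CC(=O)[C@](C)(O1)[C@H](O[Si](C)(C)C(C)(C)C)[C@@H](O[Si](CC)(CC)CC)/C=C(\C[Si](C)(C)C)C(=O)OCC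
F9 | step 10 | ethyl (4R,5S,6R,7S,8S,9R,10R)-5,9-bis(tert-butyldimethylsilyloxy)-6-hydroxy-8-(triethylsilyloxy)-1-oxo-3,10-epoxygermacra-2,11(13)-dien-12-oate | C=C(C(=O)OCC)[C@@H]1[C@H](O[Si](CC)(CC)CC)[C@@H](O[Si](C)(C)C(C)(C)C)[C@@]2(C)OC(=CC2=O)[C@H](C)[C@H](O[Si](C)(C)C(C)(C)C)[C@@H]1O
F10 | step 10 | (4R,5S,6R,7S,8S,9R,10R)-5,9-bis(tert-butyldimethylsilyloxy)-8-(triethylsilyloxy)-1-oxo-3,10-epoxygermacra-2,11(13)-dien-12,6-olide | C=C1C(=O)O[C@H]2[C@@H](O[Si](C)(C)C(C)(C)C)[C@@H](C)C3=CC(=O)[C@](C)(O3)[C@H](O[Si](C)(C)C(C)(C)C)[C@@H](O[Si](CC)(CC)CC)[C@@H]12
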